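**Plan**

1. The polyene is cut at C11=C12 and C11'=C12' (two Wittig reactions, C15 + C10 + C15), each ester C–O bond goes back to an acid chloride, the β half is cut at C6–C7 (Stille coupling of an enol triflate), and the ε side chain at C7'=C8' (cross-metathesis) and C9'–C10' (vinyl Grignard).
2. The ε ring is taken back to its C3' ketone, a 4-substituted 3,5,5-trimethylcyclohex-2-enone. Removing C4' (bonds C3'–C4' and C4'–C5') leaves a 2-methylcyclopentanone enol ether, and cutting C6'–C7' leads to 2,4,4-trimethylcyclopent-2-enone.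
3. Enabling feature: in the ε ring C6' is γ to the C3' oxygen and C5' carries the methyl group of the C4'=C5' alkene. In the ring-contracted cyclopentanone C6' is the β-carbon and C5' the α-carbon, so conjugate addition can set C6', and the O-trapped enolate marks exactly the C3'–C5' bond into which C4' is inserted.
4. Forward: cyclopentenone, asymmetric conjugate addition with silylation, cyclopropanation, ring enlargement to the cyclohexenone, reduction, myristate, side chain, ε-C15 phosphonium salt. The β ring comes from actinol and reaches its C15 salt in four steps. The β-C15 salt is joined to the C10 dialdehyde first, and the ε-C15 salt is added last.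
5. Stereochemistry: C6' by copper-catalysed asymmetric conjugate addition, C3' by CBS reduction (catalyst control, trans to C6'), C3 from (4R,6R)-actinol. E geometry comes from metathesis, syn-hydrostannation and thermal equilibration after each Wittig step.

Key step: step 3

Remark: the target is read as all-E (3R,3'R,6'R)-β,ε-carotene-3,3'-diol 3-hexadecanoate 3'-tetradecanoate; carotenoid numbering is used for positions (unprimed for the β half, primed for the ε half).

**Route**

Step 1
Reactants: 1 2,4,4-trimethylcyclopent-2-en-1-one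
Product: 3 trimethyl{[(3R)-3-ethenyl-2,4,4-trimethylcyclopent-1-en-1-yl]oxy}silane, via aluminium enolate 2 (not isolated)
Conditions: CH2=CHMgBr, Me2AlCl, Et2O, 0 °C; then 1, copper thiophene-2-carboxylate (CuTC, 5 mol%), binaphthol-derived bis(1-phenylethyl)amine phosphoramidite L* (10 mol%, antipode that gives 3R), Et2O, −30 °C; then TMSOTf, −30 °C to rt
Reagents that add atoms: vinylmagnesium bromide C=C[Mg]Br; trimethylsilyl trifluoromethanesulfonate C[Si](C)(C)OS(=O)(=O)C(F)(F)F
Why: Copper-catalysed asymmetric conjugate addition of an alkenylalane to a cyclic enone followed by O-silylation: the Lewis-acidic alane activates the hindered enone, the chiral copper–phosphoramidite complex delivers vinyl to one face of the β-carbon and so sets the centre that becomes C6', and silylation of the regiodefined aluminium enolate fixes the tetrasubstituted C1=C2 enol ether.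

Step 2
Reactants: 3 trimethyl{[(3R)-3-ethenyl-2,4,4-trimethylcyclopent-1-en-1-yl]oxy}silane
Product: 4 {[(1S,4R,5S)-4-ethenyl-3,3,5-trimethylbicyclo[3.1.0]hexan-1-yl]oxy}trimethylsilane (cyclopropane CH2 anti to vinyl)
Conditions: Et2Zn, CH2I2, CH2Cl2, 0 °C
Reagents that add atoms: diiodomethane ICI
Why: Furukawa-modified Simmons–Smith cyclopropanation, in which the electron-rich silyl enol ether reacts far faster with the zinc carbenoid than the monosubstituted vinyl group and the methylene is delivered anti to the adjacent vinyl substituent, although both new bridgehead centres are erased in step 3.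

Step 3
Reactants: 4 {[(1S,4R,5S)-4-ethenyl-3,3,5-trimethylbicyclo[3.1.0]hexan-1-yl]oxy}trimethylsilane
Product: 6 (4R)-4-ethenyl-3,5,5-trimethylcyclohex-2-en-1-one, via β-chloro ketone 5 (not isolated)
Conditions: FeCl3 (2.2 equiv), pyridine, DMF, 0 °C to rt; then NaOAc, MeOH, 65 °C
Reagents that add atoms: none
Why: Exchange of silicon for trivalent iron at oxygen gives an iron cyclopropoxide whose one-electron oxidation triggers β-scission of the zero-bridge C1–C5 bond, so that the five-membered ring and the cyclopropane merge into a six-membered β-keto radical centred on the methyl-bearing carbon, which takes chlorine from a second FeCl3 to give chloro ketone 5; sodium acetate then removes HCl by an E1cB path through the enolate of the new C4' methylene. The closest known reaction type is the Saegusa–Ito one-carbon ring enlargement of 1-siloxybicyclo[n.1.0]alkanes to cycloalkenones. No ring is closed by a new bond: the cyclohexenone arises by cleavage of the bond shared by the three- and five-membered rings, which places the carbenoid carbon (C4') between the former carbonyl carbon (C3') and the former α-carbon (C5'). No new stereocentre is kept (both bridgeheads and the transient C–Cl centre end as trigonal carbons), and the only stereocentre, C6', lies outside the reacting array and is carried through unchanged. The selectivities needed are scission of the internal and not the external cyclopropane bond, secured by the tertiary methyl-substituted radical and the strain of the fused bond, and elimination toward C4' only, secured because C4'–H is the sole hydrogen both α to the carbonyl and β to chlorine while the weak base leaves the γ-hydrogen at C6' untouched.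

Step 4
Reactants: 6 (4R)-4-ethenyl-3,5,5-trimethylcyclohex-2-en-1-one
Product: 7 (1R,4R)-4-ethenyl-3,5,5-trimethylcyclohex-2-en-1-ol
Conditions: (S)-2-methyl-CBS-oxazaborolidine (15 mol%), catecholborane, toluene, −78 °C; then H2O
Reagents that add atoms: none
Why: Corey–Bakshi–Shibata reduction, in which the (S)-oxazaborolidine binds the enone with its alkenyl flank as the large group and delivers hydride to the carbonyl face that gives the 1R carbinol (C3', trans to the C6' vinyl group) under catalyst control, catecholborane at low temperature sparing both alkenes.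

Step 5
Reactants: 7 (1R,4R)-4-ethenyl-3,5,5-trimethylcyclohex-2-en-1-ol
Product: 8 (1R,4R)-4-ethenyl-3,5,5-trimethylcyclohex-2-en-1-yl tetradecanoate
Conditions: CH3(CH2)12COCl, pyridine, DMAP (cat.), CH2Cl2, 0 °C to rt
Reagents that add atoms: tetradecanoyl chloride CCCCCCCCCCCCCC(=O)Cl
Why: DMAP-catalysed esterification (nucleophilic acyl substitution) at the hydroxyl oxygen, which leaves the C–O bond and hence the configuration at C3' untouched.

Step 6
Reactants: 8 (1R,4R)-4-ethenyl-3,5,5-trimethylcyclohex-2-en-1-yl tetradecanoate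
Product: 9 (1R,4R)-3,5,5-trimethyl-4-[(1E)-3-oxobut-1-en-1-yl]cyclohex-2-en-1-yl tetradecanoate
Conditions: methyl vinyl ketone (4 equiv), second-generation Hoveyda–Grubbs catalyst RuCl2(H2IMes)(=CH-C6H4-2-OiPr) (5 mol%), CH2Cl2, 40 °C
Reagents that add atoms: but-3-en-2-one C=CC(C)=O
Why: Olefin cross-metathesis between a monosubstituted alkene and an electron-poor enone partner, which gives the E-enone under thermodynamic control while the trisubstituted ring alkene stays inert to the ruthenium carbene.

Step 7
Reactants: 9 (1R,4R)-3,5,5-trimethyl-4-[(1E)-3-oxobut-1-en-1-yl]cyclohex-2-en-1-yl tetradecanoate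
Product: 10 (1R,4R)-4-[(1E)-3-hydroxy-3-methylpenta-1,4-dien-1-yl]-3,5,5-trimethylcyclohex-2-en-1-yl tetradecanoate (both epimers at the new carbinol carbon)
Conditions: CH2=CHMgBr (1.2 equiv), THF, −78 °C; then H2O
Reagents that add atoms: vinylmagnesium bromide C=C[Mg]Br
Why: Grignard 1,2-addition to the enone carbonyl at low temperature, faster than attack on the long-chain ester, the new carbinol centre being formed without control and lost in step 8.

Step 8
Reactants: 10 (1R,4R)-4-[(1E)-3-hydroxy-3-methylpenta-1,4-dien-1-yl]-3,5,5-trimethylcyclohex-2-en-1-yl tetradecanoate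
Product: 11 {(2E,4E)-3-methyl-5-[(1R,4R)-2,6,6-trimethyl-4-(tetradecanoyloxy)cyclohex-2-en-1-yl]penta-2,4-dien-1-yl}triphenylphosphonium bromide
Conditions: PPh3·HBr (1.05 equiv), CH2Cl2–MeOH, 0 °C to rt
Reagents that add atoms: triphenylphosphine hydrobromide [Br-].c1ccccc1[PH+](c1ccccc1)c1ccccc1
Why: Acid-promoted allylic transposition with phosphine capture (ionisation of the doubly allylic tertiary alcohol to a pentadienyl cation that PPh3 traps at the unhindered primary terminus), which should give mainly the 2E,4E salt, the secondary allylic ester being far less ionisable under these mildly acidic conditions.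

Step 9
Reactants: 12 (4R,6R)-4-hydroxy-2,2,6-trimethylcyclohexan-1-one (actinol)
Product: 13 (1R,5R)-3,3,5-trimethyl-4-oxocyclohexyl hexadecanoate
Conditions: CH3(CH2)14COCl, pyridine, DMAP (cat.), CH2Cl2, 0 °C to rt
Reagents that add atoms: hexadecanoyl chloride CCCCCCCCCCCCCCCC(=O)Cl
Why: DMAP-catalysed esterification at oxygen, which keeps the chiral-pool carbinol configuration that becomes C3.

Step 10
Reactants: 13 (1R,5R)-3,3,5-trimethyl-4-oxocyclohexyl hexadecanoate
Product: 14 (1R)-3,5,5-trimethyl-4-{[(trifluoromethyl)sulfonyl]oxy}cyclohex-3-en-1-yl hexadecanoate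
Conditions: Tf2O, 2,6-di-tert-butyl-4-methylpyridine, CH2Cl2, 0 °C to rt
Reagents that add atoms: trifluoromethanesulfonic anhydride O=S(=O)(OS(=O)(=O)C(F)(F)F)C(F)(F)F
Why: Enol triflate formation under non-nucleophilic conditions (O-triflylation of the ketone and loss of its only α-hydrogen), which creates the tetrasubstituted C5=C6 alkene regiospecifically, removes the superfluous methyl-bearing stereocentre and tolerates the ester.

Step 11
Reactants: 15 (2E)-3-methylpent-2-en-4-yn-1-ol
Product: 16 (2E,4E)-3-methyl-5-(tributylstannyl)penta-2,4-dien-1-ol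
Conditions: Bu3SnH, PdCl2(PPh3)2 (2 mol%), THF, 0 °C
Reagents that add atoms: tributyltin hydride CCCC[SnH](CCCC)CCCC
Why: Palladium-catalysed syn-hydrostannation of a terminal alkyne, which places tin mainly at the terminal carbon and gives the E-alkenylstannane with the existing E-trisubstituted alkene untouched.

Step 12
Reactants: 14 (1R)-3,5,5-trimethyl-4-{[(trifluoromethyl)sulfonyl]oxy}cyclohex-3-en-1-yl hexadecanoate; 16 (2E,4E)-3-methyl-5-(tributylstannyl)penta-2,4-dien-1-ol
Product: 17 (1R)-4-[(1E,3E)-5-hydroxy-3-methylpenta-1,3-dien-1-yl]-3,5,5-trimethylcyclohex-3-en-1-yl hexadecanoate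
Conditions: Pd2(dba)3 (2.5 mol%), AsPh3 (20 mol%), LiCl (3 equiv), NMP, 50 °C
Reagents that add atoms: none
Why: Stille cross-coupling of a hindered cyclohexenyl triflate with an alkenylstannane under ligand-accelerated conditions, forming the C6–C7 bond with retention of both alkene geometries.

Step 13
Reactants: 17 (1R)-4-[(1E,3E)-5-hydroxy-3-methylpenta-1,3-dien-1-yl]-3,5,5-trimethylcyclohex-3-en-1-yl hexadecanoate
Product: 18 {(2E,4E)-5-[(4R)-4-(hexadecanoyloxy)-2,6,6-trimethylcyclohex-1-en-1-yl]-3-methylpenta-2,4-dien-1-yl}triphenylphosphonium bromide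
Conditions: PPh3·HBr, MeOH, rt
Reagents that add atoms: triphenylphosphine hydrobromide [Br-].c1ccccc1[PH+](c1ccccc1)c1ccccc1
Why: Ionisation of the dienylic primary alcohol by HBr and capture of the delocalised cation by PPh3 at the primary carbon, the standard formation of a polyenyl Wittig salt.

Step 14
Reactants: 18 {(2E,4E)-5-[(4R)-4-(hexadecanoyloxy)-2,6,6-trimethylcyclohex-1-en-1-yl]-3-methylpenta-2,4-dien-1-yl}triphenylphosphonium bromide; 19 (2E,4E,6E)-2,7-dimethylocta-2,4,6-trienedial
Product: 21 (3R)-3-(hexadecanoyloxy)-12'-apo-β-caroten-12'-al (all-E C25 aldehyde), via phosphorus ylide 20 (not isolated)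
Conditions: 19 (3 equiv), 1,2-epoxybutane, 65 °C; then heptane, 90 °C
Reagents that add atoms: none
Why: Wittig olefination under neutral, epoxide-buffered conditions that tolerate the ester, in which the excess of the symmetric dialdehyde enforces mono-olefination and heating brings the new C11=C12 bond to E.

Step 15
Reactants: 11 {(2E,4E)-3-methyl-5-[(1R,4R)-2,6,6-trimethyl-4-(tetradecanoyloxy)cyclohex-2-en-1-yl]penta-2,4-dien-1-yl}triphenylphosphonium bromide; 21 (3R)-3-(hexadecanoyloxy)-12'-apo-β-caroten-12'-al
Product: 23 (3R,3'R,6'R)-β,ε-carotene-3,3'-diyl 3-hexadecanoate 3'-tetradecanoate (all-E), via phosphorus ylide 22 (not isolated)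
Conditions: 1,2-epoxybutane, 65 °C; then heptane, 90 °C
Reagents that add atoms: none
Why: Wittig olefination joining the two halves at C11'=C12' under neutral conditions that spare both esters and the allylic C6' centre, followed by thermal Z to E equilibration to the all-E polyene.

**Compound list**

1 | 2,4,4-trimethylcyclopent-2-en-1-one | CC1=CC(C)(C)CC1=O | starting material
2 | dimethylaluminium (3R)-3-ethenyl-2,4,4-trimethylcyclopent-1-en-1-olate | C=C[C@H]1C(C)=C(O[Al](C)C)CC1(C)C | intermediate (not isolated)
3 | trimethyl{[(3R)-3-ethenyl-2,4,4-trimethylcyclopent-1-en-1-yl]oxy}silane | C=C[C@H]1C(C)=C(O[Si](C)(C)C)CC1(C)C | intermediate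
4 | {[(1S,4R,5S)-4-ethenyl-3,3,5-trimethylbicyclo[3.1.0]hexan-1-yl]oxy}trimethylsilane | C=C[C@H]1[C@]2(C)C[C@]2(O[Si](C)(C)C)CC1(C)C | intermediate
5 | (4R)-3-chloro-4-ethenyl-3,5,5-trimethylcyclohexan-1-one (epimers at C3) | C=C[C@H]1C(C)(Cl)CC(=O)CC1(C)C | intermediate (not isolated)
6 | (4R)-4-ethenyl-3,5,5-trimethylcyclohex-2-en-1-one | C=C[C@H]1C(C)=CC(=O)CC1(C)C | intermediate
7 | (1R,4R)-4-ethenyl-3,5,5-trimethylcyclohex-2-en-1-ol | C=C[C@H]1C(C)=C[C@H](O)CC1(C)C | intermediate
8 | (1R,4R)-4-ethenyl-3,5,5-trimethylcyclohex-2-en-1-yl tetradecanoate | C=C[C@H]1C(C)=C[C@H](OC(=O)CCCCCCCCCCCCC)CC1(C)C | intermediate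
9 | (1R,4R)-3,5,5-trimethyl-4-[(1E)-3-oxobut-1-en-1-yl]cyclohex-2-en-1-yl tetradecanoate | CC(=O)/C=C/[C@H]1C(C)=C[C@H](OC(=O)CCCCCCCCCCCCC)CC1(C)C | intermediate
10 | (1R,4R)-4-[(1E)-3-hydroxy-3-methylpenta-1,4-dien-1-yl]-3,5,5-trimethylcyclohex-2-en-1-yl tetradecanoate (carbinol epimers) | C=CC(C)(O)/C=C/[C@H]1C(C)=C[C@H](OC(=O)CCCCCCCCCCCCC)CC1(C)C | intermediate
11 | {(2E,4E)-3-methyl-5-[(1R,4R)-2,6,6-trimethyl-4-(tetradecanoyloxy)cyclohex-2-en-1-yl]penta-2,4-dien-1-yl}triphenylphosphonium bromide | [Br-].c1ccccc1[P+](c1ccccc1)(c1ccccc1)C/C=C(C)/C=C/[C@H]1C(C)=C[C@H](OC(=O)CCCCCCCCCCCCC)CC1(C)C | intermediate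
12 | (4R,6R)-4-hydroxy-2,2,6-trimethylcyclohexan-1-one | O[C@@H]1C[C@@H](C)C(=O)C(C)(C)C1 | starting material
13 | (1R,5R)-3,3,5-trimethyl-4-oxocyclohexyl hexadecanoate | CCCCCCCCCCCCCCCC(=O)O[C@@H]1C[C@@H](C)C(=O)C(C)(C)C1 | intermediate
14 | (1R)-3,5,5-trimethyl-4-{[(trifluoromethyl)sulfonyl]oxy}cyclohex-3-en-1-yl hexadecanoate | CCCCCCCCCCCCCCCC(=O)O[C@@H]1CC(C)=C(OS(=O)(=O)C(F)(F)F)C(C)(C)C1 | intermediate
15 | (2E)-3-methylpent-2-en-4-yn-1-ol | C#C/C(C)=C/CO | starting material
16 | (2E,4E)-3-methyl-5-(tributylstannyl)penta-2,4-dien-1-ol | CCCC[Sn](CCCC)(CCCC)/C=C/C(C)=C/CO | intermediate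
17 | (1R)-4-[(1E,3E)-5-hydroxy-3-methylpenta-1,3-dien-1-yl]-3,5,5-trimethylcyclohex-3-en-1-yl hexadecanoate | CCCCCCCCCCCCCCCC(=O)O[C@@H]1CC(C)=C(/C=C/C(C)=C/CO)C(C)(C)C1 | intermediate
18 | {(2E,4E)-5-[(4R)-4-(hexadecanoyloxy)-2,6,6-trimethylcyclohex-1-en-1-yl]-3-methylpenta-2,4-dien-1-yl}triphenylphosphonium bromide | [Br-].CCCCCCCCCCCCCCCC(=O)O[C@@H]1CC(C)=C(/C=C/C(C)=C/C[P+](c2ccccc2)(c2ccccc2)c2ccccc2)C(C)(C)C1 | intermediate
19 | (2E,4E,6E)-2,7-dimethylocta-2,4,6-trienedial | O=C/C(C)=C/C=C/C=C(C)/C=O | starting material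
20 | {(2E,4E)-5-[(4R)-4-(hexadecanoyloxy)-2,6,6-trimethylcyclohex-1-en-1-yl]-3-methylpenta-2,4-dien-1-ylidene}triphenylphosphorane | CCCCCCCCCCCCCCCC(=O)O[C@@H]1CC(C)=C(/C=C/C(C)=C/C=P(c2ccccc2)(c2ccccc2)c2ccccc2)C(C)(C)C1 | intermediate (not isolated)
21 | (3R)-3-(hexadecanoyloxy)-12'-apo-β-caroten-12'-al | CCCCCCCCCCCCCCCC(=O)O[C@@H]1CC(C)=C(/C=C/C(C)=C/C=C/C(C)=C/C=C/C=C(C)/C=O)C(C)(C)C1 | intermediate
22 | {(2E,4E)-3-methyl-5-[(1R,4R)-2,6,6-trimethyl-4-(tetradecanoyloxy)cyclohex-2-en-1-yl]penta-2,4-dien-1-ylidene}triphenylphosphorane | c1ccccc1P(c1ccccc1)(c1ccccc1)=C/C=C(C)/C=C/[C@H]1C(C)=C[C@H](OC(=O)CCCCCCCCCCCCC)CC1(C)C | intermediate (not isolated)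
23 | (3R,3'R,6'R)-β,ε-carotene-3,3'-diyl 3-hexadecanoate 3'-tetradecanoate | CCCCCCCCCCCCCCCC(=O)O[C@@H]1CC(C)=C(/C=C/C(C)=C/C=C/C(C)=C/C=C/C=C(C)/C=C/C=C(C)/C=C/[C@H]2C(C)=C[C@H](OC(=O)CCCCCCCCCCCCC)CC2(C)C)C(C)(C)C1 | target

**Step count and risks**

Total steps: 15. Longest linear sequence: 9 (steps 1 to 8, then step 15).

Step 1 may fail through low conversion or poor face selectivity, because the β-carbon is flanked by the quaternary carbon and the α-methyl group. Fallback: set out from 1 and give up catalytic control at this stage. Copper-catalysed addition of vinylmagnesium bromide with silyl trapping (CuBr·SMe2, TMSCl, HMPA, THF, −78 °C) should give racemic trimethyl[(3-ethenyl-2,4,4-trimethylcyclopent-1-en-1-yl)oxy]silane F1. Steps 2 and 3 are run unchanged on the racemate, through the racemic siloxycyclopropane F2 and the racemic chloro ketone F3 (not isolated), to racemic 4-ethenyl-3,5,5-trimethylcyclohex-2-en-1-one F4. The CBS reduction of step 4 then acts as a reagent-controlled divergent reduction: the 4R enantiomer gives 7 and the 4S enantiomer gives the cis alcohol (1R,4S)-4-ethenyl-3,5,5-trimethylcyclohex-2-en-1-ol F5. The diastereomers are separated by chromatography and the route is rejoined at 7.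

Step 4 may fail through poor facial selectivity, because the two flanks of the carbonyl (CH=C(Me) and CH2–CMe2) differ little in size and the ring's own bias may oppose the catalyst. Fallback: set out from 6 with a stereoconvergent sequence that does not depend on face selectivity. Luche reduction (NaBH4, CeCl3·7H2O, MeOH, −78 °C) gives 7 together with its carbinol epimer (1S,4R)-4-ethenyl-3,5,5-trimethylcyclohex-2-en-1-ol F6. After separation, 7 enters step 5, while the epimer is esterified with inversion by a Mitsunobu reaction with tetradecanoic acid (PPh3, diisopropyl azodicarboxylate, THF, 0 °C). Both alcohols thus converge on 8, where the route is rejoined.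

Step 6 may fail through slow turnover at the vinyl group, which is shielded by the C1' gem-dimethyl and C5' methyl groups, so that catalyst decay and enone self-metathesis take over. Fallback: set out from 8 and build the enone by oxidative cleavage and olefination in place of metathesis. Lemieux–Johnson cleavage of the monosubstituted alkene (OsO4 cat., NaIO4, 2,6-lutidine, dioxane–water; the trisubstituted ring alkene is shielded and deactivated by the allylic acyloxy group) gives (1R,4R)-4-formyl-3,5,5-trimethylcyclohex-2-en-1-yl tetradecanoate F7. This aldehyde is used at once, to avoid epimerisation at C6', in a Wittig reaction with the stabilised ylide 1-(triphenylphosphoranylidene)propan-2-one (CH2Cl2, 40 °C) to give 9, where the route is rejoined.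

**Further compounds**

F1 | step 1 | racemic trimethyl[(3-ethenyl-2,4,4-trimethylcyclopent-1-en-1-yl)oxy]silane | C=CC1C(C)=C(O[Si](C)(C)C)CC1(C)C
F2 | step 1 | racemic [(4-ethenyl-3,3,5-trimethylbicyclo[3.1.0]hexan-1-yl)oxy]trimethylsilane (CH2 bridge anti to vinyl) | C=CC1C2(C)CC2(O[Si](C)(C)C)CC1(C)C
F3 | step 1 | racemic 3-chloro-4-ethenyl-3,5,5-trimethylcyclohexan-1-one (not isolated) | C=CC1C(C)(Cl)CC(=O)CC1(C)C
F4 | step 1 | racemic 4-ethenyl-3,5,5-trimethylcyclohex-2-en-1-one | C=CC1C(C)=CC(=O)CC1(C)C
F5 | step 1 | (1R,4S)-4-ethenyl-3,5,5-trimethylcyclohex-2-en-1-ol | C=C[C@@H]1C(C)=C[C@H](O)CC1(C)C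
F6 | step 4 | (1S,4R)-4-ethenyl-3,5,5-trimethylcyclohex-2-en-1-ol | C=C[C@H]1C(C)=C[C@@H](O)CC1(C)C
F7 | step 6 | (1R,4R)-4-formyl-3,5,5-trimethylcyclohex-2-en-1-yl tetradecanoate | O=C[C@H]1C(C)=C[C@H](OC(=O)CCCCCCCCCCCCC)CC1(C)C
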